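**Retrosynthetic overview**
1. GA65 (19) ⇐ 15-oxo-GA24 (16) by exo-face hydride delivery to C15; 16 ⇐ GA15 (12) by allylic oxidation at C15, opening of the 19,20-lactone and oxidation of C20.
2. 12 ⇐ 1-ene lactone 11 ⇐ stannylmethyl ether 8 by a [2,3]-Wittig–Still shift: this makes the C10–C20 bond and relays chirality from the 2α C–O bond to the C10 quaternary centre.
3. 8 ⇐ 3-deoxy isolactone 5 ⇐ GA7 (1): alkali-induced allylic lactone transposition puts oxygen on C2α and the alkene at C1=C10; Barton–McCombie removes the 3-OH.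
4. Ring order: carbocyclic rings A to D and the stereocentres C4, C5, C6, C8, C9, C13 are bought in 1. No carbocycle is built; only lactone rings change (19→10, then 19→2, then 19→20, then open).

Assumption: GA7 is bought as the fermentation product (sold pure and as the bulk GA4/GA7 growth-regulator mixture); GA followed by a number is the usual short name of a gibberellin, and ent-gibberellane numbering is used throughout.

The route is a paper design; conditions are typical, not optimised.

**Step 1**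
Reactants: 1 GA7
Product: 2 GA7 methyl ester
Conditions: Me3SiCHN2, MeOH–PhMe, 0 °C → rt
Reagents that add atoms: trimethylsilyldiazomethane C[Si](C)(C)C=[N+]=[N-]
Why: Diazoalkane esterification of the only carboxylic acid runs under neutral conditions, so the base- and acid-labile allylic lactone and 3-hydroxyl of ring A are untouched and no stereocentre is affected.

**Step 2**
Reactants: 2 GA7 methyl ester
Product: 3 iso-GA7 methyl ester
Conditions: NaOH (0.2 equiv, 0.01 M), MeOH–H2O 1:1, 20 °C; NaH2PO4 quench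
Reagents that add atoms: none
Why: This is the allylic lactone transposition known for GA3 → iso-GA3: the ionised 3β-hydroxyl displaces the lactone in an anti SN2′ sense (transient 2β,3β-epoxy-1(10)-ene carboxylate) and the C19 carboxylate reopens the epoxide at C2 from the α-face, which sets the 2α C–O bond cis to C19 and moves the alkene to C1=C10.

**Step 3**
Reactants: 3 iso-GA7 methyl ester
Product: 4 3-O-phenoxythiocarbonyl isolactone
Conditions: PhOC(S)Cl, DMAP (cat.), pyridine, CH2Cl2, 0 °C → rt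
Reagents that add atoms: phenyl chlorothionoformate S=C(Cl)Oc1ccccc1
Why: Acylation of the only free hydroxyl gives the thionocarbonate needed for Barton–McCombie deoxygenation without generating a free 3-alkoxide, so the lactone stays in place and no stereocentre changes.

**Step 4**
Reactants: 4 3-O-phenoxythiocarbonyl isolactone
Product: 5 3-deoxy isolactone methyl ester
Conditions: Bu3SnH, AIBN (cat.), PhMe, 100 °C
Reagents that add atoms: none
Why: In this Barton–McCombie radical deoxygenation the stannyl radical adds to C=S, β-scission gives the secondary C3 radical and Bu3SnH reduces it, the β-acyloxy group and both alkenes being inert, so the C3 stereocentre is simply erased.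

**Step 5**
Reactants: 5 3-deoxy isolactone methyl ester; 6 (iodomethyl)tributylstannane
Product: 8 2α-(tributylstannylmethoxy) diacid, via dipotassium hydroxy dicarboxylate 7 (not isolated)
Conditions: KOH, MeOH–H2O, reflux; evaporate, PhMe azeotrope; KH (1.2 equiv), 18-crown-6, THF, 0 °C; 6 (1.1 equiv), rt; aq. HCl to pH 4, 0 °C
Reagents that add atoms: potassium hydroxide [K+].[OH-]; (iodomethyl)tributylstannane 6 CCCC[Sn](CCCC)(CCCC)CI
Why: Saponification opens the bridged lactone and the hindered ester, and Williamson alkylation of the resulting trianion goes at the alkoxide, which is far more nucleophilic than the two carboxylates, so the stannylmethyl ether is installed with C2 unchanged.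

**Step 6**
Reactants: 8 2α-(tributylstannylmethoxy) diacid
Product: 11 1,2-didehydro-GA15, via trilithium alkoxide dicarboxylate 9 (not isolated), via hydroxy diacid 10 (not isolated)
Conditions: n-BuLi (3.3 equiv), THF, −78 → −40 °C; then 1 M HCl, THF, rt
Reagents that add atoms: none
Why: Tin–lithium exchange gives the α-alkoxymethyllithium, whose [2,3]-sigmatropic Wittig–Still rearrangement forms the C10–C20 bond suprafacially from the pseudoaxial 2α oxygen, so C20 enters on the α-face cis to C19 and fixes the C10 quaternary stereocentre, after which acid closes the 1,3-diaxial hydroxy acid to the δ-lactone.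

**Step 7**
Reactants: 11 1,2-didehydro-GA15
Product: 12 GA15
Conditions: H2 (1 atm, stopped at 1.0 equiv), 5% Pd on BaCO3, pyridine–THF, 20 °C
Reagents that add atoms: none
Why: Partial heterogeneous hydrogenation over pyridine-moderated Pd reduces the cis-disubstituted ring A alkene faster than the hindered exocyclic 16-methylene on the bicyclo[3.2.1]octane (the selectivity known from the partial hydrogenation of GA3 to GA1 and of GA7 to GA4), and no stereocentre is created.

**Step 8**
Reactants: 12 GA15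
Product: 14 15α-hydroxy-GA15 7→15 lactone, via 15α-hydroxy-GA15 13 (not isolated)
Conditions: SeO2 (0.5 equiv), t-BuOOH (2 equiv), CH2Cl2, 20 °C; then PPTS (cat.), 20 °C
Reagents that add atoms: selenium dioxide O=[Se]=O; tert-butyl hydroperoxide CC(C)(C)OO
Why: SeO2 allylic oxidation (ene reaction at C17, then [2,3]-sigmatropic shift of the allylseleninic acid) should hydroxylate C15 from the open exo face to give the 15α alcohol, which sits next to the 7-carboxyl and is trapped as the γ-lactone; step 9 opens any lactone and erases the C15 configuration, so unlactonised 13 or any 15β epimer can be carried along.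

**Step 9**
Reactants: 14 15α-hydroxy-GA15 7→15 lactone
Product: 16 15-oxo-GA24, via bis(tetrabutylammonium) dihydroxy dicarboxylate 15 (not isolated)
Conditions: nBu4NOH (2.1 equiv, aq.), THF, 50 °C; evaporate, PhMe azeotrope; nPr4N[RuO4] (10 mol%), NMO (4 equiv), 4 Å MS, MeCN–CH2Cl2, 20 °C; aq. HCl to pH 3
Reagents that add atoms: tetrabutylammonium hydroxide CCCC[N+](CCCC)(CCCC)CCCC.[OH-]
Why: Hydroxide opens both lactones to the bis-carboxylate, in which neither hydroxy acid can re-lactonise, and Ley–Griffith oxidation under anhydrous non-acidic conditions takes the primary C20 alcohol to the non-enolisable aldehyde and the allylic C15 alcohol to the enone without touching the alkene or over-oxidising.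

**Step 10**
Reactants: 16 15-oxo-GA24
Product: 19 GA65, via ψ-ester enone 17 (not isolated), via ψ-ester allylic alcohol 18 (not isolated)
Conditions: CeCl3·7H2O, HC(OMe)3, MeOH, 20 °C; NaBH4, −78 → −40 °C; then 0.5 M HCl–THF, 20 °C
Reagents that add atoms: water O
Why: In this Luche reduction run in the Gemal–Luche manner the C20 aldehyde is masked in situ as the cyclic lactol methyl ether with the neighbouring C19 acid, the enone is reduced 1,2 by hydride attacking C15 from the exo face (C14 side, away from the C9–C11–C12 bridge and its axial 11β-H) to give the endo 15β alcohol (15R), and dilute acid then frees the aldehyde.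

**Compound list**
1 | GA7 (3β-hydroxy, 1,16-diene, 19→10α lactone, 7-acid) | C=C1[C@@H]2CC[C@H]3[C@]45C=C[C@H](O)[C@@](C)(C(=O)O5)[C@H]4[C@H](C(=O)O)[C@]3(C2)C1 | starting material
2 | GA7 methyl ester (7-CO2Me) | C=C1[C@@H]2CC[C@H]3[C@]45C=C[C@H](O)[C@@](C)(C(=O)O5)[C@H]4[C@H](C(=O)OC)[C@]3(C2)C1 | intermediate
3 | iso-GA7 methyl ester (3β-hydroxy, 19→2α lactone, 1(10),16-diene, 7-CO2Me) | C=C1[C@@H]2CC[C@H]3C4=C[C@@H]5[C@H](O)[C@@](C)(C(=O)O5)[C@H]4[C@H](C(=O)OC)[C@]3(C2)C1 | intermediate
4 | 3-O-phenoxythiocarbonyl derivative of 3 | C=C1[C@@H]2CC[C@H]3C4=C[C@@H]5[C@H](OC(=S)Oc6ccccc6)[C@@](C)(C(=O)O5)[C@H]4[C@H](C(=O)OC)[C@]3(C2)C1 | intermediate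
5 | 3-deoxy isolactone methyl ester (19→2α lactone, 1(10),16-diene, 7-CO2Me) | C=C1[C@@H]2CC[C@H]3C4=C[C@@H]5C[C@@](C)(C(=O)O5)[C@H]4[C@H](C(=O)OC)[C@]3(C2)C1 | intermediate
6 | (iodomethyl)tributylstannane | CCCC[Sn](CCCC)(CCCC)CI | starting material
7 | dipotassium 2α-hydroxy-20-norgibberella-1(10),16-diene-7,19-dioate | C=C1[C@@H]2CC[C@H]3C4=C[C@@H](O)C[C@@](C)(C(=O)[O-])[C@H]4[C@H](C(=O)[O-])[C@]3(C2)C1.[K+].[K+] | intermediate
8 | 2α-(tributylstannylmethoxy)-20-norgibberella-1(10),16-diene-7,19-dioic acid | C=C1[C@@H]2CC[C@H]3C4=C[C@@H](OC[Sn](CCCC)(CCCC)CCCC)C[C@@](C)(C(=O)O)[C@H]4[C@H](C(=O)O)[C@]3(C2)C1 | intermediate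
9 | trilithium 20-oxidogibberella-1,16-diene-7,19-dioate (C20 α on C10) | C=C1[C@@H]2CC[C@H]3[C@]4(C[O-])C=CC[C@@](C)(C(=O)[O-])[C@H]4[C@H](C(=O)[O-])[C@]3(C2)C1.[Li+].[Li+].[Li+] | intermediate
10 | 20-hydroxygibberella-1,16-diene-7,19-dioic acid | C=C1[C@@H]2CC[C@H]3[C@]4(CO)C=CC[C@@](C)(C(=O)O)[C@H]4[C@H](C(=O)O)[C@]3(C2)C1 | intermediate
11 | 1,2-didehydro-GA15 (19→20 lactone, 1,16-diene, 7-acid) | C=C1[C@@H]2CC[C@H]3[C@]4(CO5)C=CC[C@@](C)(C5=O)[C@H]4[C@H](C(=O)O)[C@]3(C2)C1 | intermediate
12 | GA15 (19→20 lactone, 16-ene, 7-acid) | C=C1[C@@H]2CC[C@H]3[C@]4(CO5)CCC[C@@](C)(C5=O)[C@H]4[C@H](C(=O)O)[C@]3(C2)C1 | intermediate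
13 | 15α-hydroxy-GA15 (15S, hydroxyl exo, on the C14 side) | C=C1[C@@H]2CC[C@H]3[C@]4(CO5)CCC[C@@](C)(C5=O)[C@H]4[C@H](C(=O)O)[C@]3(C2)[C@H]1O | intermediate
14 | 15α-hydroxy-GA15 7→15 lactone (bis-lactone) | C=C1[C@@H]2CC[C@H]3[C@]4(CO5)CCC[C@@](C)(C5=O)[C@H]4[C@H](C(=O)O6)[C@]3(C2)[C@H]16 | intermediate
15 | bis(tetrabutylammonium) 15α,20-dihydroxygibberell-16-ene-7,19-dioate | C=C1[C@@H]2CC[C@H]3[C@]4(CO)CCC[C@@](C)(C(=O)[O-])[C@H]4[C@H](C(=O)[O-])[C@]3(C2)[C@H]1O.CCCC[N+](CCCC)(CCCC)CCCC.CCCC[N+](CCCC)(CCCC)CCCC | intermediate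
16 | 15-oxo-GA24 (15,20-dioxogibberell-16-ene-7,19-dioic acid) | C=C1[C@@H]2CC[C@H]3[C@]4(C=O)CCC[C@@](C)(C(=O)O)[C@H]4[C@H](C(=O)O)[C@]3(C2)C1=O | intermediate
17 | 15-oxo-GA24 19,20-lactol methyl ether (ψ-ester, C20 epimers) | C=C1[C@@H]2CC[C@H]3[C@]4(C(OC)O5)CCC[C@@](C)(C5=O)[C@H]4[C@H](C(=O)O)[C@]3(C2)C1=O | intermediate
18 | 15β-hydroxy ψ-ester (15R; 19,20-lactol methyl ether of 19) | C=C1[C@@H]2CC[C@H]3[C@]4(C(OC)O5)CCC[C@@](C)(C5=O)[C@H]4[C@H](C(=O)O)[C@]3(C2)[C@@H]1O | intermediate
19 | GA65 (15β-hydroxy-GA24; 15R, hydroxyl endo) | C=C1[C@@H]2CC[C@H]3[C@]4(C=O)CCC[C@@](C)(C(=O)O)[C@H]4[C@H](C(=O)O)[C@]3(C2)[C@@H]1O | target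

**Totals**
Total step count: 10. Longest linear sequence: 10 steps (1 → 19).

**Three steps most likely to fail, with fallbacks**

Step 6. The Wittig–Still shift has to bond to the fully substituted C10 next to the C19 carboxylate; a [1,2]-shift, protonation of the carbanion or attack of n-BuLi on a carboxylate could win. Fallback, setting out from 5 and coming back at 11: replace the [2,3] shift by a [3,3] Ireland–Claisen rearrangement of a glycolate and excise the extra carbon by an ionic α-hydroxy acid cleavage. Saponify 5 with KOH and methylate the dipotassium salt with MeI in DMF to the hydroxy diester F1. Acylate the 2α-hydroxyl with (tert-butyldimethylsilyloxy)acetic acid (DCC, DMAP, CH2Cl2) to the silyl glycolate F2. Rearrange its silyl ketene acetal (KN(SiMe3)2, Me3SiCl, THF, −78 → 60 °C) and strip the silyl groups with Bu4NF to the α-hydroxy acid F3; carbon is again delivered to the α-face of C10 from the 2α oxygen, and the new carbinol centre is lost in the next operation. Pb(OAc)4 in benzene at 10 °C cleaves the α-hydroxy acid to CO2 and the 20-aldehyde F4. NaBH4 in MeOH at 0 °C reduces the aldehyde, and the alkoxide closes on the C19 ester to give the lactone methyl ester F5. KOH followed by HCl then gives lactone 11.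

Step 7. The exocyclic 16-methylene may be reduced or isomerised along with the ring A alkene. Fallback, setting out from 11 and coming back at 12: mask the methylene by hydroboration. 9-BBN (in excess, since the acid consumes one equivalent) reacts far faster with the 1,1-disubstituted alkene than with the ring alkene and, after NaOH/H2O2 and acidification, gives the 17-alcohol F6. H2 over Pd on carbon saturates ring A to the saturated 17-alcohol F7. TsCl in pyridine gives the tosylate F8. KOtBu in DMSO effects β-elimination, in which H-16 is the only β-hydrogen, and regenerates the 16-methylene of 12.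

Step 10. The hindered aldehyde may be reduced together with the enone if the in situ masking is incomplete. Fallback, setting out from 16 and coming back at 19: give up the chemoselectivity and rebuild the aldehyde. NaBH4 with CeCl3·7H2O in MeOH at −78 °C reduces the enone as before (hydride on the exo face of C15); aqueous NaOH and more NaBH4 at 20 °C then reduce the aldehyde as well, and acidification closes the 19,20-lactone to 15β-hydroxy-GA15 F9. TBSOTf with 2,6-lutidine gives the silyl ether F10 (the silyl ester formed at C7 falls off on aqueous work-up). nBu4NOH opens the lactone to the bis(tetrabutylammonium) salt F11, and nPr4N[RuO4]/NMO oxidises C20 as in step 9 to the silylated aldehyde diacid F12. HF·pyridine removes the silyl group to give 19.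

**Further compounds**
F1 | step 6 | dimethyl 2α-hydroxy-20-norgibberella-1(10),16-diene-7,19-dioate | C=C1[C@@H]2CC[C@H]3C4=C[C@@H](O)C[C@@](C)(C(=O)OC)[C@H]4[C@H](C(=O)OC)[C@]3(C2)C1
F2 | step 6 | dimethyl 2α-[(tert-butyldimethylsilyloxy)acetoxy]-20-norgibberella-1(10),16-diene-7,19-dioate | C=C1[C@@H]2CC[C@H]3C4=C[C@@H](OC(=O)CO[Si](C)(C)C(C)(C)C)C[C@@](C)(C(=O)OC)[C@H]4[C@H](C(=O)OC)[C@]3(C2)C1
F3 | step 6 | 20-carboxy-20-hydroxygibberella-1,16-diene-7,19-dioic acid 7,19-dimethyl ester (C20 epimers) | C=C1[C@@H]2CC[C@H]3[C@]4(C(O)C(=O)O)C=CC[C@@](C)(C(=O)OC)[C@H]4[C@H](C(=O)OC)[C@]3(C2)C1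
F4 | step 6 | dimethyl 20-oxogibberella-1,16-diene-7,19-dioate | C=C1[C@@H]2CC[C@H]3[C@]4(C=O)C=CC[C@@](C)(C(=O)OC)[C@H]4[C@H](C(=O)OC)[C@]3(C2)C1
F5 | step 6 | 1,2-didehydro-GA15 methyl ester | C=C1[C@@H]2CC[C@H]3[C@]4(CO5)C=CC[C@@](C)(C5=O)[C@H]4[C@H](C(=O)OC)[C@]3(C2)C1
F6 | step 7 | 17-hydroxy-16,17-dihydro derivative of 11 (C16 epimers) | OCC1[C@@H]2CC[C@H]3[C@]4(CO5)C=CC[C@@](C)(C5=O)[C@H]4[C@H](C(=O)O)[C@]3(C2)C1
F7 | step 7 | 17-hydroxy-16,17-dihydro-GA15 (C16 epimers) | OCC1[C@@H]2CC[C@H]3[C@]4(CO5)CCC[C@@](C)(C5=O)[C@H]4[C@H](C(=O)O)[C@]3(C2)C1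
F8 | step 7 | 17-O-tosyl derivative of F7 | Cc6ccc(cc6)S(=O)(=O)OCC1[C@@H]2CC[C@H]3[C@]4(CO5)CCC[C@@](C)(C5=O)[C@H]4[C@H](C(=O)O)[C@]3(C2)C1
F9 | step 10 | 15β-hydroxy-GA15 | C=C1[C@@H]2CC[C@H]3[C@]4(CO5)CCC[C@@](C)(C5=O)[C@H]4[C@H](C(=O)O)[C@]3(C2)[C@@H]1O
F10 | step 10 | 15-O-tert-butyldimethylsilyl derivative of F9 | C=C1[C@@H]2CC[C@H]3[C@]4(CO5)CCC[C@@](C)(C5=O)[C@H]4[C@H](C(=O)O)[C@]3(C2)[C@@H]1O[Si](C)(C)C(C)(C)C
F11 | step 10 | bis(tetrabutylammonium) 15β-silyloxy-20-hydroxygibberell-16-ene-7,19-dioate | C=C1[C@@H]2CC[C@H]3[C@]4(CO)CCC[C@@](C)(C(=O)[O-])[C@H]4[C@H](C(=O)[O-])[C@]3(C2)[C@@H]1O[Si](C)(C)C(C)(C)C.CCCC[N+](CCCC)(CCCC)CCCC.CCCC[N+](CCCC)(CCCC)CCCC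
F12 | step 10 | 15-O-tert-butyldimethylsilyl-GA65 | C=C1[C@@H]2CC[C@H]3[C@]4(C=O)CCC[C@@](C)(C(=O)O)[C@H]4[C@H](C(=O)O)[C@]3(C2)[C@@H]1O[Si](C)(C)C(C)(C)C
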